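**Retrosynthetic overview**
1. 18 ⇐ C6=C7 dehydrogenation of aldol 17 ⇐ C7–C11 aldol of the C8 ketone 14 with acetone.
2. 14 ⇐ C4–O bond by α-face syn-hydroboration–oxidation of the Δ3 enol ester 11 (key step: fixes C3 and C4 together and keeps the acyl group), then ketal hydrolysis.
3. 11 ⇐ O-acylation of the Li/NH3 enolate of enone 7 with the (R)-2-methylbutanoyl group (sets 5α-H, trans-decalin).
4. 7 ⇐ Robinson annulation of ketal ketone 1 with ethyl vinyl ketone; a chiral-imine Michael addition sets C10.
5. Ring order: ring B is bought as cyclohexanone 1; ring A is closed onto it in step 2; no later ring formation.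

Assumption: (R)-2-methylbutanoic acid (8) is bought as the single enantiomer.
Convention: eudesmane numbering for the decalin (ring A = C1–C5, C10; ring B = C5–C10; methyls on C4 and C10; C11 = carbinol carbon on C7); β = the face of the C10 methyl. Target 18 = 3β-acyloxy, 4α-OH, 4β-Me, 5α-H, 10β-Me.

**Step 1**
Reactants: 1 7-methyl-1,4-dioxaspiro[4.5]decan-8-one (racemic); 2 (R)-1-phenylethylamine; 3 ethyl vinyl ketone
Product: 6 (R)-7-methyl-7-(3-oxopentyl)-1,4-dioxaspiro[4.5]decan-8-one, via ketimine 4 (not isolated), via Michael-adduct ketimine 5 (not isolated)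
Conditions: 2 (1.05 equiv), TsOH (cat.), toluene, reflux, Dean–Stark; then 3 (1.5 equiv), THF, 40 °C, 3 d; then 10% aq AcOH, rt, 1 h
Reagents that add atoms: water, O
Why: d'Angelo deracemising Michael addition: the imine reacts through its more substituted secondary enamine, and the (R)-auxiliary directs the enone to one face in an aza-ene-like transition state, creating the quaternary C10 (expected ≥90% ee by analogy with 2-methylcyclohexanone; the minor enantiomer becomes a separable diastereomer once the (R)-acyl group is attached).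

**Step 2**
Reactants: 6
Product: 7 (4aR)-6,6-ethylenedioxy-1,4a-dimethyl-4,4a,5,6,7,8-hexahydronaphthalen-2(3H)-one (10β-methyl ketal enone)
Conditions: NaOMe (0.5 equiv), MeOH, 60 °C
Reagents that add atoms: none
Why: Intramolecular aldol condensation (second half of the Robinson annulation): the ethyl-ketone α-carbon adds to the ring ketone and dehydration gives the tetrasubstituted enone, with the quaternary C10 untouched and the ketal stable to base.

**Step 3**
Reactants: 7; 8 (R)-2-methylbutanoic acid
Product: 11 8,8-ethylenedioxy-4,10β-dimethyl-5αH-decal-3-en-3-yl (R)-2-methylbutanoate (Δ3 enol ester), via lithium enolate 9 (not isolated), via (R)-2-methylbutanoic anhydride 10 (not isolated)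
Conditions: Li (2.2 equiv), t-BuOH (1.0 equiv), NH3/THF, −78 °C, then NH3 off; 10 (3 equiv; from 8 + DCC, CH2Cl2, 0 °C, filtered), THF, −78 → 0 °C; aq NH4Cl
Reagents that add atoms: none
Why: Dissolving-metal (Birch-type) enone reduction protonates C5 axially on the α face, anti to the C10 methyl, giving the trans-fused Δ3 lithium enolate regiospecifically; the enolate is O-acylated (enol ester formation) because C-acylation would have to build a quaternary C4, so the double-bond position and the acyl group needed for step 4 are fixed in one operation.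

**Step 4**
Reactants: 11
Product: 14 3β-[(R)-2-methylbutanoyloxy]-4α-hydroxy-4β,10β-dimethyl-5αH-decalin-8-one, via organoborane 12 (not isolated), via hydroxy ester ketal 13 (not isolated)
Conditions: BH3·SMe2 (2 equiv), THF, 0 → 35 °C; then MeOH, 30% H2O2, aq NaHCO3 (pH 8), 0 °C → rt; then 1 M HCl, THF, rt
Reagents that add atoms: hydrogen peroxide, OO; water, O
Why: Proposed new method: syn-hydroboration–oxidation of a tetrasubstituted enol ester that already carries the final acyl group: BH3 adds through the four-centre transition state from the α face (the β face of C4 is blocked by the axial C10 methyl), with boron going to C4 (β to the enol oxygen, which stabilises positive charge at C3) and hydrogen to C3, so one event sets 3α-H (hence 3β-acyloxy) and 4α-B; buffered peroxide then replaces B by OH with retention to give the trans-diequatorial 3β-acyloxy-4α-ol, the rigid trans-decalin holds B and the acyloxy group gauche so the usual β-elimination of β-acyloxyboranes has no syn- or anti-periplanar geometry, and acid then unmasks the C8 ketone; the closest known reaction type is hydroboration–oxidation of simple enol acetates and silyl enol ethers to trans-1,2-diol derivatives, which to my knowledge has not been shown for a fully substituted enol ester of an α-stereogenic acid with the ester kept.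

**Step 5**
Reactants: 14; 15 acetone
Product: 17 3β-[(R)-2-methylbutanoyloxy]-4α-hydroxy-7-(2-hydroxypropan-2-yl)-4β,10β-dimethyl-5αH-decalin-8-one (C7 epimers; both serve), via titanium enolate 16 (not isolated)
Conditions: TiCl4 (2.4 equiv), Bu3N (2.8 equiv), CH2Cl2, −78 °C; then 15 (3 equiv), −78 → −40 °C; aq NH4Cl
Reagents that add atoms: none
Why: Titanium-mediated direct crossed aldol addition between two ketones (soft enolisation with TiCl4/amine): enolisation goes to C7 because C9 is neopentyl, the non-basic titanium aldolate resists retro-aldol, the hindered α-branched ester is not enolised and the C4 hydroxyl is only masked as its titanium alkoxide; the new C7 centre is erased in step 6.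

**Step 6**
Reactants: 17
Product: 18 (1S,2S,4aR,8aR)-1-hydroxy-7-(2-hydroxypropan-2-yl)-1,4a-dimethyl-6-oxo-1,2,3,4,4a,5,6,8a-octahydronaphthalen-2-yl (2R)-2-methylbutanoate (CNP0201989.1)
Conditions: IBX (2.5 equiv), 4-methoxypyridine N-oxide (2.5 equiv), DMSO, 25 → 40 °C
Reagents that add atoms: none
Why: IBX dehydrogenation of a ketone through its enol: C10 is quaternary so the C9 side has no β-hydrogen and only the C7 enol can lose hydrogen from C6, giving the Δ6-8-one (a Baylis–Hillman-type hydroxy enone that cannot retro-aldolise), while tertiary alcohols and the ester are inert to IBX.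

**Compound list**
1 | 7-methyl-1,4-dioxaspiro[4.5]decan-8-one (racemic) | CC1CC2(OCCO2)CCC1=O | starting material
2 | (R)-1-phenylethylamine | C[C@@H](N)c1ccccc1 | starting material
3 | ethyl vinyl ketone (pent-1-en-3-one) | CCC(=O)C=C | starting material
4 | ketimine of 1 with 2 (C7 epimers, in equilibrium with the enamine) | CC1CC2(OCCO2)CCC1=N[C@H](C)c1ccccc1 | intermediate
5 | Michael-adduct ketimine (quaternary C set) | CCC(=O)CC[C@]1(C)CC2(OCCO2)CCC1=N[C@H](C)c1ccccc1 | intermediate
6 | (R)-7-methyl-7-(3-oxopentyl)-1,4-dioxaspiro[4.5]decan-8-one | CCC(=O)CC[C@]1(C)CC2(OCCO2)CCC1=O | intermediate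
7 | (4aR)-6,6-ethylenedioxy-1,4a-dimethyl-4,4a,5,6,7,8-hexahydronaphthalen-2(3H)-one | O=C1CC[C@]2(C)CC3(OCCO3)CCC2=C1C | intermediate
8 | (R)-2-methylbutanoic acid | CC[C@@H](C)C(=O)O | starting material
9 | lithium Δ3-enolate of the trans-fused ketal decalone (5α-H, 10β-Me) | [Li+].[O-]C1=C(C)[C@@H]2CCC3(OCCO3)C[C@@]2(C)CC1 | intermediate
10 | (R)-2-methylbutanoic anhydride | CC[C@@H](C)C(=O)OC(=O)[C@H](C)CC | intermediate
11 | Δ3 enol (R)-2-methylbutanoate, C8 dioxolane, 5α-H, 10β-Me | CC[C@@H](C)C(=O)OC1=C(C)[C@@H]2CCC3(OCCO3)C[C@@]2(C)CC1 | intermediate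
12 | 4α-boryl-3β-acyloxy adduct (R–BH2), C8 dioxolane | CC[C@@H](C)C(=O)O[C@H]1CC[C@]2(C)CC3(OCCO3)CC[C@H]2[C@]1(C)B | intermediate
13 | 3β-acyloxy-4α-hydroxy-4β,10β-dimethyl-5αH-decalin-8-one ethylene ketal | CC[C@@H](C)C(=O)O[C@H]1CC[C@]2(C)CC3(OCCO3)CC[C@H]2[C@]1(C)O | intermediate
14 | 3β-[(R)-2-methylbutanoyloxy]-4α-hydroxy-4β,10β-dimethyl-5αH-decalin-8-one | CC[C@@H](C)C(=O)O[C@H]1CC[C@]2(C)CC(=O)CC[C@H]2[C@]1(C)O | intermediate
15 | acetone | CC(C)=O | starting material
16 | C7(8) trichlorotitanium enolate of 14 (C4–O also titanated) | CC[C@@H](C)C(=O)O[C@H]1CC[C@]2(C)CC(O[Ti](Cl)(Cl)Cl)=CC[C@H]2[C@]1(C)O[Ti](Cl)(Cl)Cl | intermediate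
17 | 7-(2-hydroxypropan-2-yl) aldol of 14 (C7 epimer mixture) | CC[C@@H](C)C(=O)O[C@H]1CC[C@]2(C)CC(=O)C(C(C)(C)O)C[C@H]2[C@]1(C)O | intermediate
18 | CNP0201989.1 | CC[C@@H](C)C(=O)O[C@H]1CC[C@]2(C)CC(=O)C(C(C)(C)O)=C[C@H]2[C@]1(C)O | target

**Total step count:** 6. **Longest linear sequence:** 6.

**Steps most likely to fail**

Step 4 (the proposed new method). The risks are slow addition to the tetrasubstituted enol ester, reduction of the ester by borane, and loss of the ester during oxidation. The fallback uses known chemistry, sets out from 7 and comes back to the route at 13. Luche reduction (NaBH4, CeCl3·7H2O, MeOH, −20 °C) gives the 3β-allylic alcohol F2. Hydroboration of this Δ4-3β-ol (BH3·THF, then NaOH/H2O2) follows the classical pattern of α-face addition with boron next to the carbinol, and gives the 3β,4α-diol with 5α-H, F3. Selective acylation of the secondary hydroxyl with 8 (EDC, cat. DMAP, CH2Cl2) gives 13, which passes through the acid stage of step 4 to 14.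

Step 3. The risks are C- versus O-acylation, tert-butoxide consuming the anhydride, and partial epimerisation of the acyl α-centre through ketene formation. The fallback sets out from 7 and comes back at 11. The same Li/NH3 reduction is run, but the enolate is trapped with TMSCl/Et3N as the isolable trimethylsilyl enol ether F1. MeLi (THF, 0 °C) then regenerates lithium enolate 9 free of alkoxide bases, and 1.2 equiv of 10 gives 11.

Step 6. The risks are slow dehydrogenation at the hindered tertiary α-carbon and dehydration of the aldol. The fallback sets out from 17 and comes back at 18. Acid-catalysed dehydration (TsOH cat., benzene, 60 °C) gives the conjugated isopropylidene ketone F4, a pulegone-type enone. A Schenck ene reaction with singlet oxygen (O2, hν, tetraphenylporphyrin, CH2Cl2, 0 °C) puts oxygen on the β-carbon (C11) of this s-cis enone and takes hydrogen from the ring CH2 geminal to the carbonyl (C6), giving the allylic hydroperoxide F5. PPh3 reduces it to 18.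

**Further compounds**
F1 | step 3 | trimethylsilyl Δ3-enol ether of the trans-fused ketal decalone | C[Si](C)(C)OC1=C(C)[C@@H]2CCC3(OCCO3)C[C@@]2(C)CC1
F2 | step 4 | 3β-hydroxy-Δ4 ketal (allylic alcohol) | O[C@H]1CC[C@]2(C)CC3(OCCO3)CCC2=C1C
F3 | step 4 | 3β,4α-diol ketal (4β-Me, 5α-H) | O[C@H]1CC[C@]2(C)CC3(OCCO3)CC[C@H]2[C@]1(C)O
F4 | step 6 | 7-isopropylidene-8-ketone (3β-acyloxy, 4α-OH) | CC[C@@H](C)C(=O)O[C@H]1CC[C@]2(C)CC(=O)C(=C(C)C)C[C@H]2[C@]1(C)O
F5 | step 6 | 11-hydroperoxy-Δ6-8-ketone | CC[C@@H](C)C(=O)O[C@H]1CC[C@]2(C)CC(=O)C(C(C)(C)OO)=C[C@H]2[C@]1(C)O
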